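## Structural features

The target 16 (C22H29NO4) is a pentacyclic Stemona-type pyrrole alkaloid. Pyrrole ring A (N-1, C-2 to C-5) is fused across N-1/C-2 to azepine ring C and across C-2/C-3 to carbocyclic ring B. Ring B shares its C-11–C-12 bond with γ-lactone ring D, and pyrrole C-5 carries a separate α-methyl-γ-butyrolactone, ring E. The sp3 carbons are labelled C-9 (azepine CH on pyrrole C-2), C-10 (CH–ethyl), C-11 (O–CH), C-12 (CH on pyrrole C-3), C-13 (CH–CH3 of ring D), C-18 (O–CH of ring E) and C-20 (CH–CH3 of ring E); the target is 9R,10R,11S,12R,13R,18S,20S. C-9 to C-13 are five contiguous stereocentres: H-9 and H-10 are trans, the ethyl group is trans to the C-11 oxygen, lactone D is cis-fused, and the C-13 methyl sits on the concave face, so H-11, H-12 and H-13 are all cis. C-18 and C-20 form an isolated cis pair that no centre of the core can relay to. The fragile points are the electron-rich tetrasubstituted pyrrole (acid, oxidants), the ionisable pyrrolylcarbinyl C-18–O bond, the base-epimerisable C-13 and C-20, and any aldehyde with C-10 in its α-position. The real difficulty is the C-9/C-10 pair, which has no heteroatom to steer its construction, together with the late, unrelayed C-18. The key step uses the facts that N-1 is joined to C-9 by four methylenes and that C-9, C-10 and C-11 are the β-carbon, α-carbon and carbonyl carbon of a 2-ethyl enal. Attack of pyrrole C-2 on that enal closes ring C and creates C-9 and C-10 together.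

## Logic of the disconnections

16 is cut at the acyl–oxygen bond of ring E and at C-18–H, giving 14 by way of 15. C-20 then comes from the chiral pool and C-18 from a reagent-controlled reduction, the only option for a centre this remote. The gain is that the ionisable C-18–O bond exists only in the last step and the pyrrole stays acyl-deactivated until then. The demand is a face-selective reduction of a vinylogous-amide ketone beside lactone D, and a ring closure free of acid and base.

14 is cut at the pyrrole C-3–C-12 bond and at C-13–H, giving 13. This removes ring B and two stereocentres in one conjugate addition onto a butenolide. The demand is that the β-carbon of an acylpyrrole attacks, that the tether enforces the cis ring fusion, and that the enolate is protonated on the convex face.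

13 is cut at the pyrrole C-5–carbonyl bond, giving 9 and the acyl donor 12, made in the flask from 11. The reason is that C-5 is the only free α-position of 9 and that the acyl group blocks and tempers the pyrrole for the next step. 11 is traced to 10 by hydrolysis of the less hindered of two esters. The demand is regioselective acylation and regioselective hydrolysis.

9 is cut at the ring D C=C bond (ring-closing metathesis) to 8, and 8 at its ester C–O bond to 7 and methacryloyl chloride. This reduces the butenolide to an allylic alcohol. The demand is closure of a trisubstituted alkene without touching C-11.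

7 is cut at the C-11–vinyl bond, giving 6 and vinylmagnesium bromide. C-11 then arises from the aldehyde carbon under the influence of C-10. The demand is Felkin–Anh selectivity without enolisation of the aldehyde.

6 is cut at the pyrrole C-2–C-9 bond and at C-10–H, giving 5. Ring C and both carbon-only stereocentres disappear, leaving an achiral, linear enal. The demand is catalyst control of the face of the β-carbon and of the protonation at C-10 in a seven-membered closure.

5 is cut at its C=C bond into 3 and 4 (cross-metathesis), and 3 at its N–C bond into 1 and 2. Everything before the key step then takes two steps from bulk chemicals. The demand is E selectivity, which thermodynamics should supply.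

## Other disconnections considered

Alternative 1: The cut removes the C-10–ethyl bond and the C-9–C-8 bond on a ring B surrogate. Dienone A1 would take Et2Zn under Cu(OTf)2/phosphoramidite catalysis, and the zinc enolate would be allylated by the π-allyl complex formed from acetate A2 and Pd(PPh3)4, giving A3. In A3 the ketal carbon is the future C-11, the carbonyl the future pyrrole C-2, and the butenyl chain the four carbons of ring C.
- In its favour: conjugate addition to dienone ketals and allylic trapping of the enolate are established on this substrate class, and the trans C-9/C-10 relation follows from anti-allylation. On this point it is better than the chosen key step, whose C-10 centre depends on an enamine protonation.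
- Against it: no ring is formed. Nitrogen, ring A, ring C, ring D and C-11 to C-13 all remain, and a pyrrole must be built onto an α-substituted enone.
- Comparison: both plans fix C-9/C-10 first and are equal in the stereocentres the key step sets. The chosen plan has rings A and C in place at that point, whereas A3 has only ring B. One is an organometallic tandem reaction, the other an organocatalytic cascade. The route from A3 would probably be several steps longer.

Alternative 2: The cut is the O–C-11 bond of ring D. Cyclobutanone A5, from a [2+2] cycloaddition of an α-chloro ketene onto the ring B alkene A4, would undergo Baeyer–Villiger oxidation with alkaline H2O2 to give A6.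
- In its favour: the suprafacial cycloaddition guarantees the cis fusion and places oxygen and carbon anti to the ethyl group, and migration occurs with retention. Dechlorination from the convex face would leave the methyl concave. On control of C-11 and C-13 it is equal to or better than the chosen plan, which relies on a Felkin–Anh addition and a kinetic protonation.
- Against it: it presupposes rings A, B and C and the acid-sensitive vinylpyrrole A4, so it does not touch the C-9/C-10 problem. Basic peroxide also meets the epimerisable C-20 ester.
- Comparison: it needs three steps for ring D alone (cycloaddition, oxidation, dechlorination). The chosen plan needs four steps (vinyl addition, esterification, metathesis, closure), and these also close ring B.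

Alternative 3: The cut removes both N–C bonds of the pyrrole and the pyrrole C-3–C-4 bond. Dione A7 would be C-alkylated by bromoketone A8. Staudinger reduction would then release the amine, which condenses with the nearer ring carbonyl and the side-chain ketone to give A9.
- In its favour: it is convergent and forms rings A and C in one operation, one ring more than the chosen key step. Ring E arrives complete, so the uncertain late reduction at C-18 is avoided; on that point it is better.
- Against it: the key step creates no stereocentre, so the C-9/C-10 problem moves into the synthesis of A7. C-9 in A7 and C-18 in A8 are α to ketones and can epimerise, and the dione may O-alkylate. In A9, C-12 is a vinylogous-amide ketone and C-11 a plain methylene, so ring D still needs several stereocontrolled steps.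
- Comparison: its condensation chemistry is more robust than an asymmetric cascade. The overall step count is likely equal or higher once A7, A8 and ring D are counted.

Key step: step 3

Remark: the precursor 5 and product 6 of the key step were re-derived from the target and need no correction; 6 must be 2R,9R, which means bond formation on the Re face of the enal β-carbon.

Assumption: the sense of induction of a cinchona primary amine in this closure cannot be predicted with certainty. The quinidine-derived amine is written in step 3, and its quinine-derived pseudoenantiomer replaces it if the 9S series is favoured.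

Remark on the precursor: 5 keeps an unsubstituted pyrrole, because an acyl group at C-5 would switch off the nucleophile. The improvement is in its preparation: two steps by N-alkylation and cross-metathesis.

## Route

Step 1
Reactants: 1 pyrrole; 2 6-bromohex-1-ene
Product: 3 1-(hex-5-en-1-yl)-1H-pyrrole
Conditions: KOH (powder), DMSO, rt
Reagents that add atoms: none
Why: SN2 N-alkylation of potassium pyrrolide; in DMSO the dissociated anion reacts at nitrogen with a primary bromide.

Step 2
Reactants: 3 1-(hex-5-en-1-yl)-1H-pyrrole; 4 2-ethylacrolein
Product: 5 (2E)-2-ethyl-7-(1H-pyrrol-1-yl)hept-2-enal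
Conditions: 4 (4 equiv), second-generation Grubbs catalyst RuCl2(=CHPh)(PCy3)(H2IMes) (5 mol %), CH2Cl2, 40 °C
Reagents that add atoms: none
Why: Olefin cross-metathesis of a terminal alkene with a 1,1-disubstituted acrolein that does not homodimerise, so an excess of 4 drives the cross product; the trisubstituted enal should form as the E isomer (chain trans to CHO) under thermodynamic control.

Step 3
Reactants: 5 (2E)-2-ethyl-7-(1H-pyrrol-1-yl)hept-2-enal
Product: 6 (2R)-2-[(9R)-6,7,8,9-tetrahydro-5H-pyrrolo[1,2-a]azepin-9-yl]butanal
Conditions: 9-amino-9-deoxy-epi-quinidine (20 mol %), CF3CO2H (40 mol %), CHCl3 (5 mM, slow addition of 5), rt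
Reagents that add atoms: none
Why: The primary amine condenses with the α-branched aldehyde, which secondary amines activate poorly, to give an iminium ion; pyrrole C-2 adds to its β-carbon (Friedel–Crafts alkylation), the σ-complex rearomatises, and the enamine is protonated at C-10 and hydrolysed. The closest known reaction types are the secondary-amine-catalysed intramolecular alkylation of N-tethered pyrroles by enals (six-membered ring) and the cinchona primary-amine-catalysed Friedel–Crafts alkylation of indoles by α-branched enals; this case joins the two with a tether one carbon longer, an extension that has not been demonstrated. Ring C closes in a 7-exo-trig mode. C-9 is set by the catalyst, whose protonated quinuclidine and counter-anion shield one iminium face so that the pyrrole should add to the Re face of the β-carbon (9R). C-10 is set by protonation of the catalyst-bound enamine, biased by the adjacent C-9, and remains correctable because the same enamine allows re-equilibration. The step needs C-2 rather than C-3 to react: the two α-carbons are equivalent and the four-carbon tether cannot bring C-3 to the acceptor without strain. It also needs ring closure to beat intermolecular alkylation of the free α-position of the product, which high dilution and slow addition should secure.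

Step 4
Reactants: 6 (2R)-2-[(9R)-6,7,8,9-tetrahydro-5H-pyrrolo[1,2-a]azepin-9-yl]butanal
Product: 7 (3R,4R)-4-[(9R)-6,7,8,9-tetrahydro-5H-pyrrolo[1,2-a]azepin-9-yl]hex-1-en-3-ol
Conditions: CH2=CHMgBr (1.5 equiv), THF, −78 °C; aq. NH4Cl
Reagents that add atoms: vinylmagnesium bromide, C=C[Mg]Br
Why: Grignard addition under Felkin–Anh control: the bulky C-9 substituent lies anti to the incoming vinyl group, which passes the hydrogen and not the ethyl group of C-10, giving the 3R carbinol (the future 11S centre); the low temperature suppresses enolisation of the aldehyde.

Step 5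
Reactants: 7 (3R,4R)-4-[(9R)-6,7,8,9-tetrahydro-5H-pyrrolo[1,2-a]azepin-9-yl]hex-1-en-3-ol
Product: 8 (3R,4R)-4-[(9R)-6,7,8,9-tetrahydro-5H-pyrrolo[1,2-a]azepin-9-yl]hex-1-en-3-yl 2-methylprop-2-enoate
Conditions: methacryloyl chloride, Et3N, DMAP (cat.), CH2Cl2, 0 °C
Reagents that add atoms: methacryloyl chloride, CC(=C)C(=O)Cl
Why: DMAP-catalysed O-acylation; without a Lewis acid the pyrrole carbons do not compete, and no stereocentre is touched.

Step 6
Reactants: 8 (3R,4R)-4-[(9R)-6,7,8,9-tetrahydro-5H-pyrrolo[1,2-a]azepin-9-yl]hex-1-en-3-yl 2-methylprop-2-enoate
Product: 9 (5S)-3-methyl-5-{(1R)-1-[(9R)-6,7,8,9-tetrahydro-5H-pyrrolo[1,2-a]azepin-9-yl]propyl}furan-2(5H)-one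
Conditions: second-generation Grubbs catalyst RuCl2(=CHPh)(PCy3)(H2IMes) (10 mol %), toluene (5 mM), 80 °C
Reagents that add atoms: none
Why: Ring-closing metathesis of an allyl methacrylate to an α-methylbutenolide, which needs the N-heterocyclic-carbene catalyst and heat for the 1,1-disubstituted alkene; C-11 is not involved (its descriptor changes to S only through the priority rules).

Step 7
Reactants: 10 dimethyl (2S)-2-methylbutanedioate
Product: 11 (3S)-4-methoxy-3-methyl-4-oxobutanoic acid
Conditions: pig liver esterase, phosphate buffer pH 7, 1 M NaOH (pH-stat), rt; then HCl to pH 2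
Reagents that add atoms: water, O
Why: Enzymatic ester hydrolysis at the less hindered ester, remote from the methyl branch; at neutral pH the stereocentre is not epimerised.

Step 8
Reactants: 9 (5S)-3-methyl-5-{(1R)-1-[(9R)-6,7,8,9-tetrahydro-5H-pyrrolo[1,2-a]azepin-9-yl]propyl}furan-2(5H)-one; 11 (3S)-4-methoxy-3-methyl-4-oxobutanoic acid
Product: 13 methyl (2S)-2-methyl-4-{(9R)-9-[(1R)-1-((2S)-4-methyl-5-oxo-2,5-dihydrofuran-2-yl)propyl]-6,7,8,9-tetrahydro-5H-pyrrolo[1,2-a]azepin-3-yl}-4-oxobutanoate, via mixed trifluoroacetic anhydride 12 (not isolated)
Conditions: 11 (1.3 equiv), (CF3CO)2O (1.2 equiv), CH2Cl2, 0 °C; then 9 added slowly, 0 °C to rt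
Reagents that add atoms: none
Why: Friedel–Crafts acylation of a pyrrole by a mixed carboxylic–trifluoroacetic anhydride without Lewis acid; the only free α-position (pyrrole C-5) reacts, the butenolide is left alone, and the stereocentre of 11 is α to the spectator ester and not to the activated carbonyl.

Step 9
Reactants: 13 methyl (2S)-2-methyl-4-{(9R)-9-[(1R)-1-((2S)-4-methyl-5-oxo-2,5-dihydrofuran-2-yl)propyl]-6,7,8,9-tetrahydro-5H-pyrrolo[1,2-a]azepin-3-yl}-4-oxobutanoate
Product: 14 tetracyclic keto ester: methyl (2S)-2-methyl-4-oxo-4-[(9R,10R,11S,12R,13R)-ring A–D core]butanoate on pyrrole C-5 (ring B closed from pyrrole C-3 to C-12; lactone D cis-fused; 10-ethyl; 13-methyl concave)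
Conditions: AlCl3 (3.5 equiv), CH2Cl2, 0 °C to rt; ice-cold aq. NaHCO3
Reagents that add atoms: none
Why: Lewis-acid-promoted intramolecular Friedel–Crafts conjugate addition (6-exo-trig) of pyrrole C-3 onto the AlCl3-activated butenolide; C-3 is the only ring carbon within reach and the β-position not conjugated with the C-5 acyl group. The tether through C-10 allows attack only on the butenolide face syn to C-10, giving the cis fusion (12R), and protonation of the aluminium enolate on the convex face should leave the methyl concave (13R).

Step 10
Reactants: 14 tetracyclic keto ester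
Product: 16 target CNP0232452.6 (9R,10R,11S,12R,13R,18S,20S), via 18S hydroxy ester 15 (not isolated)
Conditions: (R)-Me-CBS oxazaborolidine (0.5 equiv), catecholborane (2 equiv), toluene, −40 °C; MeOH, aq. NaHCO3; then 2-hydroxypyridine (20 mol %), toluene, 60 °C
Reagents that add atoms: none
Why: Corey–Bakshi–Shibata reduction in which the pyrrolyl group acts as the large substituent, so the (R)-catalyst should give the 18S carbinol under pure reagent control; catecholborane at low temperature spares lactone D and the ester and limits over-reduction. The γ-hydroxy ester then lactonises under neutral bifunctional catalysis, which avoids acid (ionisation at C-18) and base (epimerisation at C-13 and C-20).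

## Compound list

1 | pyrrole | c1cc[nH]c1 | starting material
2 | 6-bromohex-1-ene | C=CCCCCBr | starting material
3 | 1-(hex-5-en-1-yl)-1H-pyrrole | C=CCCCCn1cccc1 | intermediate
4 | 2-ethylacrolein (2-methylidenebutanal) | CCC(=C)C=O | starting material
5 | (2E)-2-ethyl-7-(1H-pyrrol-1-yl)hept-2-enal | O=C/C(CC)=C/CCCCn1cccc1 | intermediate
6 | (2R)-2-[(9R)-6,7,8,9-tetrahydro-5H-pyrrolo[1,2-a]azepin-9-yl]butanal | CC[C@@H](C=O)[C@H]1CCCCn2cccc12 | intermediate
7 | (3R,4R)-4-[(9R)-6,7,8,9-tetrahydro-5H-pyrrolo[1,2-a]azepin-9-yl]hex-1-en-3-ol | CC[C@@H]([C@H](O)C=C)[C@H]1CCCCn2cccc12 | intermediate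
8 | (3R,4R)-4-[(9R)-6,7,8,9-tetrahydro-5H-pyrrolo[1,2-a]azepin-9-yl]hex-1-en-3-yl 2-methylprop-2-enoate | CC[C@@H]([C@H](OC(=O)C(C)=C)C=C)[C@H]1CCCCn2cccc12 | intermediate
9 | (5S)-3-methyl-5-{(1R)-1-[(9R)-6,7,8,9-tetrahydro-5H-pyrrolo[1,2-a]azepin-9-yl]propyl}furan-2(5H)-one | CC[C@@H]([C@@H]1OC(=O)C(C)=C1)[C@H]2CCCCn3cccc23 | intermediate
10 | dimethyl (2S)-2-methylbutanedioate | COC(=O)C[C@H](C)C(=O)OC | starting material
11 | (3S)-4-methoxy-3-methyl-4-oxobutanoic acid | OC(=O)C[C@H](C)C(=O)OC | intermediate
12 | (3S)-4-methoxy-3-methyl-4-oxobutanoic trifluoroacetic anhydride (not isolated) | FC(F)(F)C(=O)OC(=O)C[C@H](C)C(=O)OC | intermediate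
13 | methyl (2S)-2-methyl-4-{(9R)-9-[(1R)-1-((2S)-4-methyl-5-oxo-2,5-dihydrofuran-2-yl)propyl]-6,7,8,9-tetrahydro-5H-pyrrolo[1,2-a]azepin-3-yl}-4-oxobutanoate | CC[C@@H]([C@@H]1OC(=O)C(C)=C1)[C@H]2CCCCn3c(C(=O)C[C@H](C)C(=O)OC)ccc23 | intermediate
14 | tetracyclic keto ester, methyl (2S)-2-methyl-4-oxo-4-[(9R,10R,11S,12R,13R)-ring A–D core]butanoate on pyrrole C-5 | CC[C@H]1[C@@H]2OC(=O)[C@H](C)[C@@H]2c2cc(C(=O)C[C@H](C)C(=O)OC)n3c2[C@@H]1CCCC3 | intermediate
15 | tetracyclic hydroxy ester, methyl (2S,4S)-4-hydroxy-2-methyl-4-[(9R,10R,11S,12R,13R)-ring A–D core]butanoate (not isolated) | CC[C@H]1[C@@H]2OC(=O)[C@H](C)[C@@H]2c2cc([C@@H](O)C[C@H](C)C(=O)OC)n3c2[C@@H]1CCCC3 | intermediate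
16 | CNP0232452.6, (9R,10R,11S,12R,13R,18S,20S)-pentacycle with rings A–E | CC[C@H]1[C@@H]2OC(=O)[C@H](C)[C@@H]2c2cc([C@@H]3C[C@H](C)C(=O)O3)n3c2[C@@H]1CCCC3 | target

## Step count and least certain steps

Total: 10 steps. Longest linear sequence: 9 steps (steps 1–6 and 8–10, from 1 and 2); step 7 is a one-step side branch.

**Step 3 (key step).**
- Risk: iminium formation from the hindered α-branched enal may be slow, so that acid-induced oligomerisation of the pyrrole or intermolecular alkylation overtakes the seven-membered closure. Facial discrimination in a flexible seven-membered transition state may be poor, and the protonation at C-10 may be unselective.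
- Fallback, from 3 back to 6: cross-metathesis of 3 with crotonaldehyde gives (E)-7-(1H-pyrrol-1-yl)hept-2-enal F1. A secondary-amine iminium cyclisation of the kind documented for linear N-tethered pyrrole enals, with (5S)-5-benzyl-2,2,3-trimethylimidazolidin-4-one trifluoroacetate or its enantiomer, whichever gives the 9R series, should then close ring C to (R)-2-(6,7,8,9-tetrahydro-5H-pyrrolo[1,2-a]azepin-9-yl)acetaldehyde F2. Condensation with (S)-1-amino-2-(methoxymethyl)pyrrolidine gives the SAMP hydrazone F3. Deprotonation with LiN(iPr)2 and alkylation with EtI should set C-10 under auxiliary control (by the usual azaenolate model, the 10R centre), giving the ethylated hydrazone F4. Cleavage with aqueous CuCl2 in THF at pH 7 returns 6.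

**Step 9.**
- Risk: the β-carbon of the acylpyrrole may be too weak a nucleophile for the activated butenolide, so that decomposition competes. Prolonged exposure to the Lewis acid may also allow equilibration at C-13 away from the concave methyl.
- Fallback, from 9 back to 14: the order is reversed. The more nucleophilic, non-acylated pyrrole 9 is cyclised under high dilution with a milder Lewis acid (Me2AlCl, CH2Cl2, −20 °C) to the tetracyclic lactone with free pyrrole C-5, F5. In F5 the lactone α-hydrogen is the only acidic C–H, so C-13 can be reset if needed by deprotonation with LiN(iPr)2 and kinetic protonation on the convex face. Acylation of F5 with 12 at its single free α-position then gives 14.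

**Step 10.**
- Risk: the vinylogous-amide ketone may react slowly, leading to incomplete conversion or poor face selectivity. The boron alkoxide may ionise and be over-reduced, and C-18 may scramble during lactonisation.
- Fallback, from 14 back to 16: kinetic reagent control is replaced by thermodynamic control. Luche reduction (NaBH4, CeCl3·7H2O, MeOH, −20 °C) gives 15 together with its 18R epimer F6, and lactonisation gives 16 together with the 18R lactone F7. After separation, F7 is equilibrated at C-18 with catalytic camphorsulfonic acid in CH2Cl2, through reversible ionisation of the pyrrolylcarbinyl C–O bond. This should favour the cis-3,5-disubstituted lactone 16, which is normally the more stable isomer, and the remainder is recycled.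

**Step 4.**
- Risk: facial selectivity may be modest, because the two substituents at C-10 are both alkyl, and some enolisation at C-10 may occur.
- Fallback, from 6 back to 8: the epimers are separated, and the unwanted (3S,4R)-alcohol F8 is converted by Mitsunobu esterification with methacrylic acid (PPh3, diisopropyl azodicarboxylate, THF, 0 °C). This inverts the carbinol centre and gives 8 directly, so both epimers converge.

## Further compounds

F1 | step 3 | (E)-7-(1H-pyrrol-1-yl)hept-2-enal | O=C/C=C/CCCCn1cccc1
F2 | step 3 | (R)-2-(6,7,8,9-tetrahydro-5H-pyrrolo[1,2-a]azepin-9-yl)acetaldehyde | O=CC[C@H]1CCCCn2cccc12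
F3 | step 3 | (E)-N-[(2S)-2-(methoxymethyl)pyrrolidin-1-yl]-2-[(9R)-6,7,8,9-tetrahydro-5H-pyrrolo[1,2-a]azepin-9-yl]ethan-1-imine | COC[C@@H]1CCCN1/N=C/C[C@H]2CCCCn3cccc23
F4 | step 3 | (E,2R)-N-[(2S)-2-(methoxymethyl)pyrrolidin-1-yl]-2-[(9R)-6,7,8,9-tetrahydro-5H-pyrrolo[1,2-a]azepin-9-yl]butan-1-imine | COC[C@@H]1CCCN1/N=C/[C@H](CC)[C@H]2CCCCn3cccc23
F5 | step 9 | (9R,10R,11S,12R,13R)-tetracyclic lactone (rings A–D) with unsubstituted pyrrole C-5 | CC[C@H]1[C@@H]2OC(=O)[C@H](C)[C@@H]2c2ccn3c2[C@@H]1CCCC3
F6 | step 10 | 18R hydroxy ester, C-18 epimer of 15 | CC[C@H]1[C@@H]2OC(=O)[C@H](C)[C@@H]2c2cc([C@H](O)C[C@H](C)C(=O)OC)n3c2[C@@H]1CCCC3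
F7 | step 10 | 18R lactone, C-18 epimer of 16 | CC[C@H]1[C@@H]2OC(=O)[C@H](C)[C@@H]2c2cc([C@H]3C[C@H](C)C(=O)O3)n3c2[C@@H]1CCCC3
F8 | step 4 | (3S,4R)-4-[(9R)-6,7,8,9-tetrahydro-5H-pyrrolo[1,2-a]azepin-9-yl]hex-1-en-3-ol | CC[C@@H]([C@@H](O)C=C)[C@H]1CCCCn2cccc12
A1 | alternative 1 | 4,4-dimethoxycyclohexa-2,5-dien-1-one | COC1(OC)C=CC(=O)C=C1
A2 | alternative 1 | (E)-4-[(tert-butyldimethylsilyl)oxy]but-2-en-1-yl acetate | CC(=O)OC/C=C/CO[Si](C)(C)C(C)(C)C
A3 | alternative 1 | (5R,6R)-6-[(E)-4-(tert-butyldimethylsilyloxy)but-2-en-1-yl]-5-ethyl-4,4-dimethoxycyclohex-2-en-1-one | CC[C@@H]1[C@@H](C/C=C/CO[Si](C)(C)C(C)(C)C)C(=O)C=CC1(OC)OC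
A4 | alternative 2 | ring B alkene (C-11=C-12) of the ring A–C core with the C-5 keto ester side chain | CC[C@H]1C=Cc2cc(C(=O)C[C@H](C)C(=O)OC)n3c2[C@@H]1CCCC3
A5 | alternative 2 | α-chloro-α-methyl cyclobutanone cis-fused to ring B at C-11/C-12 | CC[C@H]1[C@@H]2C(=O)[C@@](C)(Cl)[C@@H]2c2cc(C(=O)C[C@H](C)C(=O)OC)n3c2[C@@H]1CCCC3
A6 | alternative 2 | α-chloro-α-methyl fused lactone (ring D with chlorine at C-13) | CC[C@H]1[C@@H]2OC(=O)[C@@](C)(Cl)[C@@H]2c2cc(C(=O)C[C@H](C)C(=O)OC)n3c2[C@@H]1CCCC3
A7 | alternative 3 | (4R,5S)-4-(4-azidobutyl)-5-ethylcyclohexane-1,3-dione | CC[C@H]1CC(=O)CC(=O)[C@@H]1CCCCN=[N+]=[N-]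
A8 | alternative 3 | (3S,5S)-5-(2-bromoacetyl)-3-methyloxolan-2-one | BrCC(=O)[C@@H]1C[C@H](C)C(=O)O1
A9 | alternative 3 | ring B ketone (C-12 carbonyl) of the azepine-fused pyrrole with ring E in place | CC[C@H]1CC(=O)c2cc([C@@H]3C[C@H](C)C(=O)O3)n3c2[C@@H]1CCCC3
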